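**Strategy.** The ten-membered carbocycle contains a hexa-1,5-diene, C10=C1–C2–C3–C4=C5 (germacrane numbering; lactone on C7/C8, C14 on C10, C15 on C4), whose central C2–C3 bond is exactly the σ-bond a Cope rearrangement makes. The ring is therefore closed by ring expansion of a six-membered precursor (C5–C10 bonded) that carries cis vinyl and 3-acyloxyprop-1-en-2-yl groups and a formyl group on quaternary C10. One [3,3] shift cleaves C5–C10, forms C2–C3, and sets the ring-cis C1=C10 and ring-trans C4=C5 geometries through a chair transition state fixed by the trans-fused lactone; conjugation of the new enal pulls the equilibrium. The precursor comes from a butenolide Diels–Alder adduct.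

Key step: step 13

Remark: all intermediates are labelled by germacrane numbering (C1–C10 are the carbons of the final ten-membered ring, C11–C13 the lactone carbons with C12 the carbonyl, C14 sits on C10, C15 on C4). 2-(Hydroxymethyl)acrylic acid, Cp2TiMe2 and lithium acetylide–ethylenediamine are assumed to be purchased.

Step 1
Reactants: 1 (S)-5-(hydroxymethyl)furan-2(5H)-one
Product: 2 (S)-5-[(tert-butyldimethylsilyloxy)methyl]furan-2(5H)-one
Conditions: TBSCl, imidazole, DMF, 0 °C to rt
Reagents that add atoms: tert-butyldimethylsilyl chloride, CC(C)(C)[Si](C)(C)Cl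
Why: Imidazole-mediated silylation of the primary alcohol is mild enough to leave the base-sensitive butenolide stereocentre untouched; no new stereocentre.

Step 2
Reactants: 2 (S)-5-[(tert-butyldimethylsilyloxy)methyl]furan-2(5H)-one; 3 buta-1,3-diene
Product: 4 (3S,3aS,7aR)-3-[(tert-butyldimethylsilyloxy)methyl]-3a,4,7,7a-tetrahydroisobenzofuran-1(3H)-one (cis-fused; lactone carbonyl = C1 on C10, carbinol carbon = C4 on C5)
Conditions: butadiene (excess), BHT (cat.), toluene, 210 °C, sealed tube
Reagents that add atoms: none
Why: Thermal Diels–Alder reaction in which the diene adds to the butenolide face anti to the CH2OTBS group, so the C4 stereocentre (destroyed later) sets C5 and C10 with cis ring fusion.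

Step 3
Reactants: 4 cis-fused Diels–Alder lactone
Product: 6 cis-fused lactone with a dimethoxymethyl group (C14) on C10, cis to H-5, via trimethylsilyl ketene acetal 5 (not isolated)
Conditions: LDA (LiN(iPr)2), THF, −78 °C; TMSCl; solvent exchange; HC(OMe)3, TMSOTf (10 mol%), CH2Cl2, −78 °C
Reagents that add atoms: trimethyl orthoformate, COC(OC)OC
Why: Mukaiyama-type alkylation of the lactone silyl ketene acetal by the dimethoxycarbenium ion, which enters anti to C6 on the convex face of the cis-fused bicycle and so makes C10 quaternary with the masked formyl carbon C14 trans to the C5 side chain.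

Step 4
Reactants: 6 dimethoxymethyl lactone
Product: 7 cyclohex-3-ene diol (C10: CH2OH = C1 and CH(OMe)2 = C14; C5: (S)-CH(OH)CH2OTBS; C1 and C4 cis)
Conditions: LiAlH4, THF, 0 °C
Reagents that add atoms: none
Why: Hydride reduction of the lactone to the 1,4-diol places two hydroxyl groups on one ring face as directing groups, while acetal and silyl ether are inert.

Step 5
Reactants: 7 diol
Product: 8 7,8-epoxy diol (epoxide oxygen cis to C1 and C4)
Conditions: VO(acac)2 (5 mol%), t-BuOOH, CH2Cl2, 0 °C to rt
Reagents that add atoms: tert-butyl hydroperoxide, CC(C)(C)OO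
Why: Hydroxyl-directed vanadium-catalysed epoxidation delivers oxygen to the ring face that carries the two carbinol side chains, which sets C7 and C8.

Step 6
Reactants: 8 epoxy diol
Product: 9 epoxy keto aldehyde (C1 = CHO on C10, C4 = ketone on C5)
Conditions: (COCl)2, DMSO, CH2Cl2, −78 °C; Et3N, −78 to −20 °C
Reagents that add atoms: none
Why: Swern oxidation activates both hydroxyls before base is added, so the 1,4-diol should give the keto aldehyde without lactol formation, and the weak amine base should not enolise the γ,δ-epoxy ketone.

Step 7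
Reactants: 9 epoxy keto aldehyde
Product: 10 epoxy diene (C10: vinyl and CH(OMe)2; C5: 3-(TBSO)prop-1-en-2-yl, cis to the vinyl group)
Conditions: Cp2TiMe2 (excess), toluene, 65 °C, dark
Reagents that add atoms: dimethyltitanocene, [CH3-].[CH3-].[Ti+4].c1cc[cH-]c1.c1cc[cH-]c1
Why: Petasis methylenation converts both carbonyl groups into methylene groups under non-basic conditions, avoiding the C5 enolisation (epimerisation or cyclopropane formation with the epoxide) that a Wittig ylide could cause.

Step 8
Reactants: 10 epoxy diene
Product: 11 trans-2-ethynylcyclohexanol (C7 ethynyl; C8 hydroxyl cis to the vinyl and propenyl groups)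
Conditions: lithium acetylide–ethylenediamine complex, DMSO, rt to 40 °C
Reagents that add atoms: lithium acetylide–ethylenediamine, [Li+].[C-]#C.NCCN
Why: SN2 epoxide opening occurs trans-diaxially at C7 with inversion (Fürst–Plattner rule), because attack at C8 would meet the syn-axial dimethoxymethyl group on C10.

Step 9
Reactants: 11 trans-2-ethynylcyclohexanol
Product: 12 (7R,8S) trans-fused α-methylene γ-lactone still carrying the C14 acetal and the C15 silyl ether
Conditions: PdCl2 (cat.), SnCl2 (cat.), PPh3, CO (7 atm), MeCN, 70 °C
Reagents that add atoms: carbon monoxide, [C-]#[O+]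
Why: Palladium-catalysed cyclocarbonylation of a homopropargylic alcohol (alkoxycarbonyl–palladium formation, syn insertion of the alkyne, protonolysis) gives the α-methylene lactone directly with the trans ring fusion fixed by C7 and C8.

Step 10
Reactants: 12 methylene lactone acetal
Product: 13 hydroxy aldehyde (C14 = CHO on C10, C15 = CH2OH)
Conditions: 1 M aq. HCl–THF (1:4), 0 °C to rt
Reagents that add atoms: water, O
Why: Aqueous acid hydrolyses the dimethyl acetal and the TBS ether in one operation; quaternary C10 cannot epimerise and the trans-diaxial formyl group and side chain cannot form a hemiacetal.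

Step 11
Reactants: 14 2-(hydroxymethyl)acrylic acid
Product: 16 2-[(tert-butyldimethylsilyloxy)methyl]acrylic acid, via bis-silylated acid 15 (not isolated)
Conditions: TBSCl (2.2 equiv), imidazole, DMF, rt; then THF–H2O–AcOH, rt
Reagents that add atoms: tert-butyldimethylsilyl chloride, CC(C)(C)[Si](C)(C)Cl
Why: Bis-silylation followed by selective hydrolysis of the labile silyl ester gives the O-protected acid for coupling.

Step 12
Reactants: 13 hydroxy aldehyde; 16 2-[(tert-butyldimethylsilyloxy)methyl]acrylic acid
Product: 17 cis-dialkenyl formyl lactone with C15 esterified (Cope substrate)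
Conditions: N,N'-diisopropylcarbodiimide, DMAP (cat.), CH2Cl2, 0 °C to rt
Reagents that add atoms: none
Why: Steglich esterification of the primary allylic alcohol should leave the hindered non-enolisable aldehyde and the lactone untouched.

Step 13
Reactants: 17 cis-dialkenyl formyl lactone
Product: 18 ten-membered enal (C14 = CHO on C10; C9 and C2 cis across C1=C10; C3 and C6 trans across C4=C5)
Conditions: degassed toluene (5 mM), BHT (cat.), 130 °C, sealed tube
Reagents that add atoms: none
Why: Thermal [3,3]-sigmatropic (Cope) rearrangement of the hexa-1,5-diene C2=C1–C10–C5–C4=C3: the C5–C10 bond of the cyclohexane breaks while C2–C3 forms, the closest known reactions being the Cope equilibrium of 1,2-dialkenylcyclohexanes with cyclodeca-1,5-dienes (elemane–germacrane) and the conjugation-driven Cope shift of 3-formylhexa-1,5-dienes. The ten-membered ring is closed by a four-carbon ring expansion through a six-membered chair transition state, suprafacial on both allyl units. No stereocentre is created: C5 and C10 are consumed and their cis relationship is translated into one ring-cis (C1=C10) and one ring-trans (C4=C5) double bond, while C7 and C8 are untouched. The selectivity needed is which alkene becomes ring-cis: the trans-fused lactone allows only the cyclohexane chair with the C5 propenyl group axial and the C10 vinyl group equatorial, so in the single accessible chair transition state C9 is axial (ends cis to C2), C6 equatorial (ends trans to C3) and C14 ends trans to C2. The equilibrium should be pulled to the macrocycle by conjugation of the formyl group with the new C1=C10 bond, by loss of the quaternary centre and by release of the two axial substituents.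

Step 14
Reactants: 18 ten-membered enal
Product: 19 C14 allylic alcohol
Conditions: NaBH4, CeCl3·7H2O, MeOH, −78 °C
Reagents that add atoms: none
Why: Luche reduction should give selective 1,2-reduction of the enal at low temperature without conjugate reduction of the α-methylene lactone or the acrylate.

Step 15
Reactants: 19 C14 allylic alcohol
Product: 20 C14 acetate
Conditions: Ac2O, pyridine, DMAP (cat.), CH2Cl2, 0 °C
Reagents that add atoms: acetic anhydride, CC(=O)OC(C)=O
Why: Standard acetylation of the only free (primary allylic) hydroxyl group.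

Step 16
Reactants: 20 C14 acetate
Product: 21 CNP0126545.1, (7R,8S)-14-acetoxy-15-[2-(hydroxymethyl)acryloyloxy]germacra-1(10),4,11(13)-trien-12,8-olide with ring-cis C1=C10 and ring-trans C4=C5
Conditions: HF·pyridine, pyridine–THF, 0 °C to rt
Reagents that add atoms: none
Why: Buffered fluoride cleavage of the primary TBS ether should leave the acetate, both acrylate-type esters and the acid-sensitive cyclodecadiene intact.

**Compound list**

1 | (S)-5-(hydroxymethyl)furan-2(5H)-one | O=C1O[C@H](CO)C=C1 | starting material
2 | (S)-5-[(tert-butyldimethylsilyloxy)methyl]furan-2(5H)-one | O=C1O[C@H](CO[Si](C)(C)C(C)(C)C)C=C1 | intermediate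
3 | buta-1,3-diene | C=CC=C | starting material
4 | (3S,3aS,7aR)-3-[(tert-butyldimethylsilyloxy)methyl]-3a,4,7,7a-tetrahydroisobenzofuran-1(3H)-one | O=C1O[C@H](CO[Si](C)(C)C(C)(C)C)[C@H]2CC=CC[C@@H]12 | intermediate
5 | trimethylsilyl ketene acetal of 4 (C10=C1–OSiMe3) | C[Si](C)(C)OC1=C2CC=CC[C@@H]2[C@@H](CO[Si](C)(C)C(C)(C)C)O1 | intermediate (not isolated)
6 | cis-fused lactone with CH(OMe)2 (C14) on C10, cis to H-5 | O=C1O[C@H](CO[Si](C)(C)C(C)(C)C)[C@H]2CC=CC[C@@]12C(OC)OC | intermediate
7 | cyclohex-3-ene diol (C10: CH2OH and CH(OMe)2; C5: (S)-CH(OH)CH2OTBS; C1 and C4 cis) | OC[C@]1(C(OC)OC)CC=CC[C@@H]1[C@H](O)CO[Si](C)(C)C(C)(C)C | intermediate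
8 | 7,8-epoxy diol, epoxide cis to C1 and C4 | OC[C@]1(C(OC)OC)C[C@@H]2O[C@@H]2C[C@@H]1[C@H](O)CO[Si](C)(C)C(C)(C)C | intermediate
9 | epoxy keto aldehyde (C1 formyl, C4 ketone) | O=C[C@]1(C(OC)OC)C[C@@H]2O[C@@H]2C[C@@H]1C(=O)CO[Si](C)(C)C(C)(C)C | intermediate
10 | epoxy diene (C10 vinyl cis to C5 3-(TBSO)prop-1-en-2-yl; C14 acetal trans) | C=C[C@]1(C(OC)OC)C[C@@H]2O[C@@H]2C[C@@H]1C(=C)CO[Si](C)(C)C(C)(C)C | intermediate
11 | trans-2-ethynylcyclohexanol (C7 ethynyl, C8 OH cis to both alkenyl groups) | C=C[C@]1(C(OC)OC)C[C@H](O)[C@@H](C#C)C[C@@H]1C(=C)CO[Si](C)(C)C(C)(C)C | intermediate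
12 | (7R,8S) trans-fused α-methylene γ-lactone with C14 acetal and C15 OTBS | C=C[C@]1(C(OC)OC)C[C@@H]2OC(=O)C(=C)[C@H]2C[C@@H]1C(=C)CO[Si](C)(C)C(C)(C)C | intermediate
13 | hydroxy aldehyde (C14 formyl on C10, C15 hydroxymethyl) | C=C[C@]1(C=O)C[C@@H]2OC(=O)C(=C)[C@H]2C[C@@H]1C(=C)CO | intermediate
14 | 2-(hydroxymethyl)acrylic acid | C=C(CO)C(=O)O | starting material
15 | tert-butyldimethylsilyl 2-[(tert-butyldimethylsilyloxy)methyl]acrylate | C=C(CO[Si](C)(C)C(C)(C)C)C(=O)O[Si](C)(C)C(C)(C)C | intermediate (not isolated)
16 | 2-[(tert-butyldimethylsilyloxy)methyl]acrylic acid | C=C(CO[Si](C)(C)C(C)(C)C)C(=O)O | intermediate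
17 | Cope substrate: cis-1-vinyl-2-(3-acyloxyprop-1-en-2-yl)cyclohexane with formyl on C10 and trans-fused α-methylene lactone | C=C[C@]1(C=O)C[C@@H]2OC(=O)C(=C)[C@H]2C[C@@H]1C(=C)COC(=O)C(=C)CO[Si](C)(C)C(C)(C)C | intermediate
18 | ten-membered enal (C14 formyl; ring-cis C1=C10, ring-trans C4=C5) | C=C(CO[Si](C)(C)C(C)(C)C)C(=O)OC/C1=C\C[C@@H]2C(=C)C(=O)O[C@H]2C/C(C=O)=C\CC1 | intermediate
19 | C14 allylic alcohol | C=C(CO[Si](C)(C)C(C)(C)C)C(=O)OC/C1=C\C[C@@H]2C(=C)C(=O)O[C@H]2C/C(CO)=C\CC1 | intermediate
20 | C14 acetate, side-chain OTBS | C=C(CO[Si](C)(C)C(C)(C)C)C(=O)OC/C1=C\C[C@@H]2C(=C)C(=O)O[C@H]2C/C(COC(C)=O)=C\CC1 | intermediate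
21 | CNP0126545.1 | C=C(CO)C(=O)OC/C1=C\C[C@@H]2C(=C)C(=O)O[C@H]2C/C(COC(C)=O)=C\CC1 | target

**Total step count:** 16. **Longest linear sequence:** 15 steps (steps 1–10 and 12–16).

**Steps most likely to fail**

1. Step 13 (Cope ring expansion). The sigmatropic equilibrium may stop short of full conversion, and prolonged heating may start radical polymerisation of the two acrylate-type units. The fallback turns the single thermodynamic pass into a reductive trapping and recycling sequence. It sets out from 17: the mixture is heated only to equilibrium, cooled and treated with NaBH4/CeCl3·7H2O in MeOH at −78 °C. The rearranged enal 18 is thereby taken on as allylic alcohol 19, where the fallback rejoins the route. Unrearranged 17 is reduced to the neopentylic primary alcohol F1, which is separated, re-oxidised to 17 with Dess–Martin periodinane and resubmitted, so the equilibrium is drained cycle by cycle.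

2. Step 9 (cyclocarbonylation). The alkoxycarbonyl–palladium intermediate may insert into the nearby C10 vinyl group instead of the alkyne, or lactonisation may stall because hydroxyl and alkyne must first become diequatorial. The fallback replaces the alkyne/CO logic by a malonate annulation. It sets out from epoxide 10: diethyl malonate and NaOEt in refluxing EtOH should open the epoxide at C7 and lactonise to the α-ethoxycarbonyl trans-lactone F2. LiOH in THF–H2O followed by mild acidification should give the α-carboxy lactone F3. Aqueous formaldehyde and Et2NH, then NaOAc/AcOH at 70 °C (decarboxylative Mannich elimination), should give 12, where the route is rejoined.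

3. Step 3 (quaternary C10–C14 bond). The hindered tetrasubstituted ketene acetal may be protodesilylated back to 4 faster than it is alkylated by the orthoformate-derived cation. The fallback builds C14 by aldol and oxidation instead. It sets out from 4: LDA followed by gaseous formaldehyde should give the 7a-hydroxymethyl lactone F4 with the same facial control. Dess–Martin periodinane with NaHCO3 should give the non-enolisable 7a-formyl lactone F5. HC(OMe)3 and PPTS in MeOH should convert it into acetal 6, where the route is rejoined.

**Further compounds**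

F1 | step 13 | primary alcohol from reduction of unrearranged 17 (C14 = CH2OH) | C=C[C@]1(CO)C[C@@H]2OC(=O)C(=C)[C@H]2C[C@@H]1C(=C)COC(=O)C(=C)CO[Si](C)(C)C(C)(C)C
F2 | step 9 | α-ethoxycarbonyl trans-fused lactone (C14 acetal, C15 OTBS) | C=C[C@]1(C(OC)OC)C[C@@H]2OC(=O)C(C(=O)OCC)[C@H]2C[C@@H]1C(=C)CO[Si](C)(C)C(C)(C)C
F3 | step 9 | α-carboxy trans-fused lactone (C14 acetal, C15 OTBS) | C=C[C@]1(C(OC)OC)C[C@@H]2OC(=O)C(C(O)=O)[C@H]2C[C@@H]1C(=C)CO[Si](C)(C)C(C)(C)C
F4 | step 3 | cis-fused lactone with hydroxymethyl (C14) on C10 | O=C1O[C@H](CO[Si](C)(C)C(C)(C)C)[C@H]2CC=CC[C@@]12CO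
F5 | step 3 | cis-fused lactone with formyl (C14) on C10 | O=C1O[C@H](CO[Si](C)(C)C(C)(C)C)[C@H]2CC=CC[C@@]12C=O
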